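Ring C is cut at C3–C4 and O1–C2. The atoms O1–C8a–C4a–C4 are the oxadiene of an o-quinone methide of phloroglucinol ring A, and C2–C3 with the electron-rich ring B is a styrene. One chiral-acid-catalysed oxa-[4+2] cycloaddition therefore closes ring C, forms both bonds and sets C2 (S), leaving only C4 to be oxidised to the ketone. The precursor is a salicyl alcohol: ring A with the C8a hydroxyl free, the 5- and 7-oxygens as MOM ethers, the hydroxymethyl carbon as future C4, and the (R)-lavandulyl chain already on C8, installed by Negishi coupling of enantiopure lavandulylzinc iodide.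

Key step: step 9

Remarks and assumptions
- Lavandulyl stands for 5-methyl-2-(prop-1-en-2-yl)hex-4-en-1-yl; its descriptor refers to C2 of that chain. MOM is methoxymethyl.
- The spatial arrangement of (S)-lavandulol is that of the (R)-lavandulyl group on an arene: CH2OH, CH2I and CH2Zn outrank isopropenyl, whereas CH2–aryl ranks below it.
- Assumption: the lipase acetylates (R)-lavandulol faster, so the unreacted alcohol is the S enantiomer (checked by optical rotation and chiral GC); were the preference reversed, the acetate fraction would be methanolysed and used.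
- The phosphoric acid antipode that delivers 2S in step 9 is to be found by experiment and used.

Step 1
Reactants: 1 2,4,6-trihydroxybenzaldehyde
Product: 2 2-hydroxy-4,6-bis(methoxymethoxy)benzaldehyde
Conditions: MOMCl (2.2 equiv), i-Pr2NEt, CH2Cl2, 0 °C → rt
Reagents that add atoms: chloromethyl methyl ether (MOMCl), COCCl
Why: O-alkylation with MOMCl etherifies the para hydroxyl and one of the two equivalent ortho hydroxyls, while the remaining ortho hydroxyl, hydrogen-bonded to the formyl group, is the least nucleophilic and stays free, which later dictates where the methide forms.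

Step 2
Reactants: 2 2-hydroxy-4,6-bis(methoxymethoxy)benzaldehyde
Product: 3 2-hydroxy-3-iodo-4,6-bis(methoxymethoxy)benzaldehyde
Conditions: NIS (1.05 equiv), DMF, 0 °C → rt, dark
Reagents that add atoms: N-iodosuccinimide, O=C1CCC(=O)N1I
Why: Electrophilic aromatic iodination should go to C3, which is ortho to the chelated free phenol, para to the 6-ether and less crowded than C5 between two MOM ethers (the usual halogenation site of 2-hydroxy-4,6-dialkoxyaryl carbonyl compounds), the regiochemistry being confirmed by HMBC before going on.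

Step 3
Reactants: 4 racemic lavandulol, (2RS)-5-methyl-2-(prop-1-en-2-yl)hex-4-en-1-ol
Product: 5 (S)-lavandulol, (2S)-5-methyl-2-(prop-1-en-2-yl)hex-4-en-1-ol (recovered unreacted alcohol)
Conditions: vinyl acetate, immobilised Candida antarctica lipase B, MTBE, rt, run past half conversion; chromatography
Reagents that add atoms: none
Why: Lipase-catalysed kinetic resolution by irreversible transesterification acetylates the faster-reacting R alcohol, and running past half conversion (a second pass if needed) should leave the S alcohol in high enantiomeric purity.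

Step 4
Reactants: 5 (S)-lavandulol
Product: 6 (S)-lavandulyl iodide, (3S)-3-(iodomethyl)-2,6-dimethylhepta-1,5-diene
Conditions: I2, PPh3, imidazole, CH2Cl2, 0 °C → rt
Reagents that add atoms: iodine, II
Why: Appel iodination of a primary alcohol proceeds by SN2 displacement at CH2 and leaves the adjacent stereocentre and both alkenes untouched.

Step 5
Reactants: 6 (S)-lavandulyl iodide; 3 2-hydroxy-3-iodo-4,6-bis(methoxymethoxy)benzaldehyde
Product: 8 2-hydroxy-4,6-bis(methoxymethoxy)-3-[(R)-lavandulyl]benzaldehyde, via (S)-lavandulylzinc iodide 7 (not isolated)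
Conditions: 6, Zn dust (activated with BrCH2CH2Br/TMSCl), LiCl, THF, 40 °C; then slow addition (1.5 equiv) to 3, Pd(OAc)2 (3 mol%), SPhos (2-dicyclohexylphosphino-2',6'-dimethoxybiphenyl, 6 mol%), THF, rt → 45 °C
Reagents that add atoms: none
Why: LiCl-assisted zinc insertion into the primary iodide followed by Negishi sp3–sp2 coupling under a bulky biarylphosphine palladium catalyst, which favours reductive elimination over β-hydride elimination and tolerates the aldehyde and (with slow addition) the free phenol, joins C8 to the side chain without touching the stereocentre, whose descriptor alone changes from S to R.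

Step 6
Reactants: 9 4-hydroxy-2-methoxybenzaldehyde
Product: 10 2-methoxy-4-(methoxymethoxy)benzaldehyde
Conditions: MOMCl, i-Pr2NEt, CH2Cl2, 0 °C → rt
Reagents that add atoms: chloromethyl methyl ether (MOMCl), COCCl
Why: Standard MOM protection of a phenol by O-alkylation keeps the para oxygen a strong donor for the cycloaddition.

Step 7
Reactants: 10 2-methoxy-4-(methoxymethoxy)benzaldehyde
Product: 11 1-ethenyl-2-methoxy-4-(methoxymethoxy)benzene
Conditions: Ph3PCH3Br, KOtBu, THF, 0 °C → rt
Reagents that add atoms: methyltriphenylphosphonium bromide, C[P+](c1ccccc1)(c1ccccc1)c1ccccc1.[Br-]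
Why: Wittig methylenation of an aromatic aldehyde with the unstabilised ylide gives the styrene, which is acid-sensitive and is stored cold and used fresh.

Step 8
Reactants: 8 2-hydroxy-4,6-bis(methoxymethoxy)-3-[(R)-lavandulyl]benzaldehyde
Product: 12 2-(hydroxymethyl)-3,5-bis(methoxymethoxy)-6-[(R)-lavandulyl]phenol
Conditions: NaBH4, THF/MeOH, 0 °C; pH 7 buffer work-up; used crude at once
Reagents that add atoms: none
Why: Borohydride reduction of the chelated aldehyde at low temperature with neutral work-up avoids base- or acid-triggered methide formation (over-reduction or self-condensation), and the labile salicyl alcohol is carried on without chromatography.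

Step 9
Reactants: 12 2-(hydroxymethyl)-3,5-bis(methoxymethoxy)-6-[(R)-lavandulyl]phenol; 11 1-ethenyl-2-methoxy-4-(methoxymethoxy)benzene
Product: 14 (2S)-5,7-bis(methoxymethoxy)-2-[2-methoxy-4-(methoxymethoxy)phenyl]-8-[(R)-lavandulyl]chromane, via ring A o-quinone methide 13 (not isolated)
Conditions: 11 (3 equiv), 3,3'-bis(2,4,6-triisopropylphenyl)-1,1'-binaphthyl-2,2'-diyl hydrogen phosphate (10 mol%; the antipode that gives 2S), 5 Å MS, toluene, −20 °C, slow addition of 12
Reagents that add atoms: none
Why: Proposed new method: the chiral phosphoric acid ionises the benzylic alcohol of 12, helped by the ortho and para oxygens of ring A, to o-quinone methide 13, which stays hydrogen-bonded (or ion-paired after protonation) to the chiral phosphate; the CH2 terminus of 11 then adds to the methide carbon (C3–C4) and the ring A oxygen collapses onto the benzylic cation stabilised by the ortho-methoxy and para-MOM-oxy groups of ring B (O1–C2), an asynchronous inverse-electron-demand oxa-[4+2] cycloaddition. The closest known reaction types are thermal or acid-promoted cycloadditions of phloroglucinol-type o-quinone methides with alkenes and chiral Brønsted acid-catalysed [4+2] reactions of aryl-substituted o-quinone methides with styrenes; what is new is enantiocontrol with a methide that is unsubstituted at its terminal carbon. Ring C, the six-membered pyran, closes by this intermolecular [4+2] annulation, its second bond by capture of the C2 cation by O1 within the ion pair. The new C2 stereocentre is controlled by the catalyst, whose phosphate sits on O1 next to the forming O1–C2 bond and blocks one face of the styrene carbon (antipode chosen for 2S), the remote lavandulyl centre giving no useful bias. The step needs regioselectivity (aryl at C2, fixed by the polarity of methide and styrene), methide formation toward C8a only (fixed by the single free phenol, hence the 8-lavandulyl pattern) and chemoselectivity for 11 over the side-chain alkenes and the free C6–H of ring A (secured by the much higher nucleophilicity and excess of 11 and by slow addition of 12).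

Step 10
Reactants: 14 (2S)-5,7-bis(methoxymethoxy)-2-[2-methoxy-4-(methoxymethoxy)phenyl]-8-[(R)-lavandulyl]chromane
Product: 15 (2S)-5,7-bis(methoxymethoxy)-2-[2-methoxy-4-(methoxymethoxy)phenyl]-8-[(R)-lavandulyl]chroman-4-ol (both C4 epimers)
Conditions: 2,3-dichloro-5,6-dicyano-1,4-benzoquinone (DDQ, 1.5 equiv), CH2Cl2/pH 7 phosphate buffer (10:1), 0 °C
Reagents that add atoms: water, O
Why: DDQ benzylic oxidation by hydride abstraction should take the pseudo-axial C4–H, aligned with the π system of ring A and giving a cation stabilised by O1, the 5-oxygen and the 7-oxygen that water captures (the reaction type used at C4 of O-protected flavan-3-ols), whereas the equally activated C1'' methylene of the side chain is hindered by its branched neighbour and two ortho oxygens.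

Step 11
Reactants: 15 (2S)-5,7-bis(methoxymethoxy)-2-[2-methoxy-4-(methoxymethoxy)phenyl]-8-[(R)-lavandulyl]chroman-4-ol
Product: 16 (2S)-5,7-bis(methoxymethoxy)-2-[2-methoxy-4-(methoxymethoxy)phenyl]-8-[(R)-lavandulyl]chroman-4-one
Conditions: Dess–Martin periodinane, NaHCO3, CH2Cl2, 0 °C → rt
Reagents that add atoms: none
Why: Dess–Martin oxidation of a secondary benzylic alcohol under bicarbonate buffer converges both C4 epimers to the ketone without acid that could ionise C4 or base that could open ring C and scramble C2.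

Step 12
Reactants: 16 (2S)-5,7-bis(methoxymethoxy)-2-[2-methoxy-4-(methoxymethoxy)phenyl]-8-[(R)-lavandulyl]chroman-4-one
Product: 18 leachianone A, (2S)-5,7-dihydroxy-2-(4-hydroxy-2-methoxyphenyl)-8-[(R)-lavandulyl]chroman-4-one, via tris(trimethylsilyl) ether 17 (not isolated)
Conditions: TMSOTf (8 equiv), 2,2'-bipyridyl (12 equiv), CH3CN, 0 °C → rt; then H2O, rt
Reagents that add atoms: none
Why: Silyl triflate/2,2'-bipyridyl cleavage of aryl MOM ethers transfers each methoxymethyl unit to bipyridyl and leaves the phenols as TMS ethers 17, hydrolysed on adding water, so that no strong protic acid reaches the 1,5-diene next to the 7-hydroxyl and no base reaches the C2 centre.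

Compound list
1 | 2,4,6-trihydroxybenzaldehyde | O=Cc1c(O)cc(O)cc1O | starting material
2 | 2-hydroxy-4,6-bis(methoxymethoxy)benzaldehyde | O=Cc1c(O)cc(OCOC)cc1OCOC | intermediate
3 | 2-hydroxy-3-iodo-4,6-bis(methoxymethoxy)benzaldehyde | O=Cc1c(O)c(I)c(OCOC)cc1OCOC | intermediate
4 | racemic lavandulol, (2RS)-5-methyl-2-(prop-1-en-2-yl)hex-4-en-1-ol | C=C(C)C(CO)CC=C(C)C | starting material
5 | (S)-lavandulol, (2S)-5-methyl-2-(prop-1-en-2-yl)hex-4-en-1-ol | C=C(C)[C@H](CC=C(C)C)CO | intermediate
6 | (S)-lavandulyl iodide, (3S)-3-(iodomethyl)-2,6-dimethylhepta-1,5-diene | C=C(C)[C@H](CC=C(C)C)CI | intermediate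
7 | (S)-lavandulylzinc iodide, [(2S)-5-methyl-2-(prop-1-en-2-yl)hex-4-en-1-yl]zinc iodide (LiCl complex in THF) | C=C(C)[C@H](CC=C(C)C)C[Zn]I | intermediate
8 | 2-hydroxy-4,6-bis(methoxymethoxy)-3-[(2R)-5-methyl-2-(prop-1-en-2-yl)hex-4-en-1-yl]benzaldehyde | C=C(C)[C@H](CC=C(C)C)Cc1c(O)c(C=O)c(OCOC)cc1OCOC | intermediate
9 | 4-hydroxy-2-methoxybenzaldehyde | COc1cc(O)ccc1C=O | starting material
10 | 2-methoxy-4-(methoxymethoxy)benzaldehyde | COCOc1ccc(C=O)c(OC)c1 | intermediate
11 | 1-ethenyl-2-methoxy-4-(methoxymethoxy)benzene | C=Cc1ccc(OCOC)cc1OC | intermediate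
12 | 2-(hydroxymethyl)-3,5-bis(methoxymethoxy)-6-[(2R)-5-methyl-2-(prop-1-en-2-yl)hex-4-en-1-yl]phenol | C=C(C)[C@H](CC=C(C)C)Cc1c(OCOC)cc(OCOC)c(CO)c1O | intermediate
13 | 3,5-bis(methoxymethoxy)-6-methylidene-2-[(2R)-5-methyl-2-(prop-1-en-2-yl)hex-4-en-1-yl]cyclohexa-2,4-dien-1-one | C=C(C)[C@H](CC=C(C)C)CC1=C(OCOC)C=C(OCOC)C(=C)C1=O | intermediate
14 | (2S)-5,7-bis(methoxymethoxy)-2-[2-methoxy-4-(methoxymethoxy)phenyl]-8-[(2R)-5-methyl-2-(prop-1-en-2-yl)hex-4-en-1-yl]chromane | C=C(C)[C@H](CC=C(C)C)Cc1c(OCOC)cc(OCOC)c2c1O[C@H](c1ccc(OCOC)cc1OC)CC2 | intermediate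
15 | (2S)-5,7-bis(methoxymethoxy)-2-[2-methoxy-4-(methoxymethoxy)phenyl]-8-[(2R)-5-methyl-2-(prop-1-en-2-yl)hex-4-en-1-yl]chroman-4-ol, C4 epimers | C=C(C)[C@H](CC=C(C)C)Cc1c(OCOC)cc(OCOC)c2c1O[C@H](c1ccc(OCOC)cc1OC)CC2O | intermediate
16 | (2S)-5,7-bis(methoxymethoxy)-2-[2-methoxy-4-(methoxymethoxy)phenyl]-8-[(2R)-5-methyl-2-(prop-1-en-2-yl)hex-4-en-1-yl]chroman-4-one | C=C(C)[C@H](CC=C(C)C)Cc1c(OCOC)cc(OCOC)c2c1O[C@H](c1ccc(OCOC)cc1OC)CC2=O | intermediate
17 | (2S)-2-[2-methoxy-4-(trimethylsilyloxy)phenyl]-8-[(2R)-5-methyl-2-(prop-1-en-2-yl)hex-4-en-1-yl]-5,7-bis(trimethylsilyloxy)chroman-4-one | C=C(C)[C@H](CC=C(C)C)Cc1c(O[Si](C)(C)C)cc(O[Si](C)(C)C)c2c1O[C@H](c1ccc(O[Si](C)(C)C)cc1OC)CC2=O | intermediate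
18 | leachianone A, (2S)-5,7-dihydroxy-2-(4-hydroxy-2-methoxyphenyl)-8-[(2R)-5-methyl-2-(prop-1-en-2-yl)hex-4-en-1-yl]chroman-4-one | C=C(C)[C@H](CC=C(C)C)Cc1c(O)cc(O)c2c1O[C@H](c1ccc(O)cc1OC)CC2=O | target

Total step count: 12. Longest linear sequence: 8 steps (steps 1, 2, 5, 8, 9, 10, 11, 12 from 1; equally steps 3, 4, 5, 8, 9, 10, 11, 12 from 4).

Steps most likely to fail

Step 9 (proposed new method).
- What may go wrong: facial discrimination at C2 may be weak, because the methide carbon carries no substituent and the catalyst holds only O1. The methide may be intercepted by the free C6–H of another ring A (Friedel–Crafts self-condensation) or by a side-chain alkene. The acid may reopen the benzylic O1–C2 bond of the product and erode the C2 configuration.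
- Fallback with known chemistry, setting out from 8 and returning at 14: commercial 4'-hydroxy-2'-methoxyacetophenone is protected (MOMCl, i-Pr2NEt) as 1-[2-methoxy-4-(methoxymethoxy)phenyl]ethanone F1. Claisen–Schmidt condensation of this ketone with 8 (KOH, EtOH) should give the 2-hydroxychalcone (E)-3-{2-hydroxy-4,6-bis(methoxymethoxy)-3-[(R)-lavandulyl]phenyl}-1-[2-methoxy-4-(methoxymethoxy)phenyl]prop-2-en-1-one F2. Conjugate reduction with [(Ph3P)CuH]6 and a silane, which leaves isolated alkenes alone, gives the dihydrochalcone 3-{2-hydroxy-4,6-bis(methoxymethoxy)-3-[(R)-lavandulyl]phenyl}-1-[2-methoxy-4-(methoxymethoxy)phenyl]propan-1-one F3. Asymmetric transfer hydrogenation with RuCl[(R,R)-TsNCH(Ph)CH(Ph)NH2](p-cymene) in HCO2H/Et3N gives the (R)-carbinol (1R)-3-{2-hydroxy-4,6-bis(methoxymethoxy)-3-[(R)-lavandulyl]phenyl}-1-[2-methoxy-4-(methoxymethoxy)phenyl]propan-1-ol F4. Mitsunobu etherification (PPh3, DIAD, THF, 0 °C) then closes ring C through the free phenol with inversion and delivers 14 with the 2S configuration.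

Step 10.
- What may go wrong: hydride may be lost from C2–H, which is benzylic to the electron-rich ring B and next to O1, leading to ring opening, or from C1'' of the side chain. The C4 cation may lose a C3 proton to a flav-3-ene that is oxidised on to a flavylium ion, destroying C2.
- Fallback, setting out from 8 (with 11) and returning at 16: the C4 oxygen is carried through the cycloaddition instead of being introduced afterwards. Aldehyde 8 is converted with trimethyl orthoformate and a trace of acid into the dimethyl acetal 2-(dimethoxymethyl)-3,5-bis(methoxymethoxy)-6-[(R)-lavandulyl]phenol F5. Under the chiral phosphoric acid of step 9 (enantiomer chosen for the 2S configuration of F6; or Sc(OTf)3, as in the three-component chroman synthesis from salicylaldehydes, orthoformate and alkenes, followed by separation of C2 epimers) this loses methanol to a methoxy-substituted methide, which adds 11 to give the 4-methoxyflavan (2S)-4-methoxy-5,7-bis(methoxymethoxy)-2-[2-methoxy-4-(methoxymethoxy)phenyl]-8-[(R)-lavandulyl]chromane F6. Its C4–H, flanked by ring A and an ether oxygen, is then by far the best hydride donor, so DDQ in wet CH2Cl2 should cleave the benzylic methyl ether straight to 16, replacing steps 8 to 11.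

Step 5.
- What may go wrong: oxidative addition and transmetalation at the di-ortho-substituted, electron-rich iodide may be slow, so that protonation of the zinc reagent by the phenol or β-hydride elimination of the alkylpalladium intermediate takes over.
- Fallback, setting out from 6 and returning at 8: copper-catalysed borylation of 6 (B2pin2, CuI, PPh3, LiOMe, DMF, rt) gives the pinacol boronate 4,4,5,5-tetramethyl-2-[(2S)-5-methyl-2-(prop-1-en-2-yl)hex-4-en-1-yl]-1,3,2-dioxaborolane F7. KHF2 in aqueous MeOH converts it into potassium trifluoro[(2S)-5-methyl-2-(prop-1-en-2-yl)hex-4-en-1-yl]borate F8. Suzuki–Miyaura coupling of this salt with 3 (Pd(OAc)2, RuPhos (2-dicyclohexylphosphino-2',6'-diisopropoxybiphenyl), K2CO3, toluene/H2O, 80 °C), a protocol for primary alkyltrifluoroborates that is indifferent to the free phenol, should give 8.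

Further compounds
F1 | step 9 | 1-[2-methoxy-4-(methoxymethoxy)phenyl]ethanone | CC(=O)c1ccc(OCOC)cc1OC
F2 | step 9 | (E)-3-{2-hydroxy-4,6-bis(methoxymethoxy)-3-[(2R)-5-methyl-2-(prop-1-en-2-yl)hex-4-en-1-yl]phenyl}-1-[2-methoxy-4-(methoxymethoxy)phenyl]prop-2-en-1-one | C=C(C)[C@H](CC=C(C)C)Cc1c(O)c(/C=C/C(=O)c2ccc(OCOC)cc2OC)c(OCOC)cc1OCOC
F3 | step 9 | 3-{2-hydroxy-4,6-bis(methoxymethoxy)-3-[(2R)-5-methyl-2-(prop-1-en-2-yl)hex-4-en-1-yl]phenyl}-1-[2-methoxy-4-(methoxymethoxy)phenyl]propan-1-one | C=C(C)[C@H](CC=C(C)C)Cc1c(O)c(CCC(=O)c2ccc(OCOC)cc2OC)c(OCOC)cc1OCOC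
F4 | step 9 | (1R)-3-{2-hydroxy-4,6-bis(methoxymethoxy)-3-[(2R)-5-methyl-2-(prop-1-en-2-yl)hex-4-en-1-yl]phenyl}-1-[2-methoxy-4-(methoxymethoxy)phenyl]propan-1-ol | C=C(C)[C@H](CC=C(C)C)Cc1c(O)c(CC[C@@H](O)c2ccc(OCOC)cc2OC)c(OCOC)cc1OCOC
F5 | step 10 | 2-(dimethoxymethyl)-3,5-bis(methoxymethoxy)-6-[(2R)-5-methyl-2-(prop-1-en-2-yl)hex-4-en-1-yl]phenol | C=C(C)[C@H](CC=C(C)C)Cc1c(OCOC)cc(OCOC)c(C(OC)OC)c1O
F6 | step 10 | (2S)-4-methoxy-5,7-bis(methoxymethoxy)-2-[2-methoxy-4-(methoxymethoxy)phenyl]-8-[(2R)-5-methyl-2-(prop-1-en-2-yl)hex-4-en-1-yl]chromane, C4 epimers | C=C(C)[C@H](CC=C(C)C)Cc1c(OCOC)cc(OCOC)c2c1O[C@H](c1ccc(OCOC)cc1OC)CC2OC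
F7 | step 5 | 4,4,5,5-tetramethyl-2-[(2S)-5-methyl-2-(prop-1-en-2-yl)hex-4-en-1-yl]-1,3,2-dioxaborolane | C=C(C)[C@H](CC=C(C)C)CB1OC(C)(C)C(C)(C)O1
F8 | step 5 | potassium trifluoro[(2S)-5-methyl-2-(prop-1-en-2-yl)hex-4-en-1-yl]borate | C=C(C)[C@H](CC=C(C)C)C[B-](F)(F)F.[K+]
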